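**Retrosynthetic overview**
1. The depside ester bond O4–C(=O) between ring B and ring A is cut last. Ring A comes from purchased methyl 2,4-dihydroxy-3,6-dimethylbenzoate by chlorination at C5', benzyl protection and saponification.
2. The plan rests on the hexasubstituted ring B: C1 CO2Me, C2 OH, C3 CH3 lying between the two oxygens O2 and O4, C4 O-acyl, and neighbouring CH3 groups on C5 and C6.
3. Ring B is cut into 2,3-dimethylcyclobutenone (C1, C2 with O2, C5, C6 and their methyls) and 1-(triisopropylsilyloxy)propyne (C3 with its methyl, C4 with O4). The vinylketene/siloxyalkyne benzannulation forms C2–C3, C4–C5 and C1–C2, leaves O2 free and O4 silylated, and leaves C1–H for formylation, oxidation and esterification.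
4. Ring order: the four-membered ring first (dichloroketene + but-2-yne), then ring B by the benzannulation; ring A is carried in intact and joined at O4 after desilylation.

Key step: step 4

Remark: the target has no stereocentre. Ring B is numbered C1 (CO2Me) to C6 as above; ring A is numbered from its carbonyl-bearing carbon as C1', so the chlorine sits on C5'.

**Step 1**
Reactants: 1 but-2-yne; 2 trichloroacetyl chloride
Product: 4 4,4-dichloro-2,3-dimethylcyclobut-2-en-1-one, via dichloroketene 3 (not isolated)
Conditions: Zn–Cu couple, Et2O/DME, rt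
Reagents that add atoms: none
Why: Zinc dechlorinates 2 to dichloroketene 3, which should add to the symmetrical alkyne in the known ketene–alkyne [2+2] cycloaddition, DME binding the ZnCl2 that could otherwise isomerize the product.

**Step 2**
Reactants: 4 4,4-dichloro-2,3-dimethylcyclobut-2-en-1-one
Product: 5 2,3-dimethylcyclobut-2-en-1-one
Conditions: Zn dust, AcOH, TMEDA, EtOH, 0 °C to rt
Reagents that add atoms: none
Why: Zinc-mediated reductive dechlorination of an α,α-dichloroketone, buffered by TMEDA/AcOH, should remove both chlorines without reducing the enone or opening the strained ring.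

**Step 3**
Reactants: 6 ethyl acetate
Product: 9 triisopropyl(prop-1-yn-1-yloxy)silane, via dibromomethyl adduct 7 (not isolated), via lithium prop-1-yn-1-olate 8 (not isolated)
Conditions: CH2Br2, LiTMP (lithium 2,2,6,6-tetramethylpiperidide), THF, −78 °C; then 6; n-BuLi, −78 °C to rt; then i-Pr3SiCl, −78 to 0 °C
Reagents that add atoms: dibromomethane, BrCBr; triisopropylsilyl chloride, CC(C)[Si](Cl)(C(C)C)C(C)C
Why: Kowalski ester homologation, in which LiCHBr2 adds to the ester carbonyl faster than it enolizes it to give adduct 7, bromine–lithium exchange with loss of ethoxide triggers a 1,2-methyl shift to ynolate 8, and the bulky silyl chloride silylates 8 on oxygen, not on carbon.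

**Step 4**
Reactants: 5 2,3-dimethylcyclobut-2-en-1-one; 9 triisopropyl(prop-1-yn-1-yloxy)silane
Product: 14 2,4,5-trimethyl-3-(triisopropylsilyloxy)phenol, via vinylketene 10 (not isolated), via 4-alkenylcyclobutenone 11 (not isolated), via dienylketene 12 (not isolated), via cyclohexa-2,4-dienone 13 (not isolated)
Conditions: PhMe, sealed tube, 80 °C then 110 °C, slight excess of 9
Reagents that add atoms: none
Why: Heating should open 5 by four-electron conrotatory cleavage of its C(=O)–CH2 bond to vinylketene 10, whose ketene C=C adds to siloxyalkyne 9 in a [2+2] cycloaddition to give 11. A second four-electron opening gives dienylketene 12, a six-electron disrotatory electrocyclization joins the ketene carbon to the terminal CH2 (target C2–C1) and so closes the six-membered ring B as dienone 13, and tautomerization gives phenol 14. This is the Danheiser benzannulation of a cyclobutenone with a siloxyalkyne, the known route to resorcinol monosilyl ethers. No stereocentre results, since the quaternary carbon of 11 forms racemic and becomes planar again in 12. The selectivity needed is the regiochemistry of the [2+2] step, secured by the polarized ynol ether: its nucleophilic methyl-bearing carbon bonds to the electrophilic ketene carbonyl carbon, so that methyl ends between O2 (the former ketene oxygen, free OH) and O4 (OTIPS). Ketene dimerization should be held back by the excess of electron-rich alkyne and by the reversible opening of 5, which keeps the concentration of 10 low.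

**Step 5**
Reactants: 14 2,4,5-trimethyl-3-(triisopropylsilyloxy)phenol
Product: 16 2-hydroxy-3,5,6-trimethyl-4-(triisopropylsilyloxy)benzaldehyde, via 2-(hydroxymethyl)phenol 15 (not isolated)
Conditions: MgCl2, Et3N, (CH2O)n, MeCN, reflux; then aq. HCl
Reagents that add atoms: paraformaldehyde (as formaldehyde), C=O
Why: Casnati–Skattebøl ortho-formylation, in which the magnesium phenoxide delivers formaldehyde to the only free ortho carbon and a second formaldehyde oxidizes benzylic alcohol 15 by hydride transfer, while the aryl TIPS ether shielded by two ortho methyls should survive.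

**Step 6**
Reactants: 16 2-hydroxy-3,5,6-trimethyl-4-(triisopropylsilyloxy)benzaldehyde
Product: 17 2-hydroxy-3,5,6-trimethyl-4-(triisopropylsilyloxy)benzoic acid
Conditions: NaClO2, NaH2PO4, 2-methylbut-2-ene, t-BuOH/THF/H2O, 0 °C to rt
Reagents that add atoms: sodium chlorite, [Na+].[O-]Cl=O
Why: Pinnick (Lindgren) oxidation should convert the hindered hydroxybenzaldehyde to the acid, the alkene scavenging HOCl so that the electron-rich, fully substituted ring is neither chlorinated nor oxidized.

**Step 7**
Reactants: 17 2-hydroxy-3,5,6-trimethyl-4-(triisopropylsilyloxy)benzoic acid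
Product: 18 methyl 2-hydroxy-3,5,6-trimethyl-4-(triisopropylsilyloxy)benzoate
Conditions: MeI, KHCO3, DMF, rt
Reagents that add atoms: iodomethane, CI
Why: Carboxylate SN2 alkylation, in which KHCO3 ionizes only the acid and not the hydrogen-bonded C2 phenol, and attack of the carboxylate oxygen on MeI is insensitive to the two ortho substituents.

**Step 8**
Reactants: 18 methyl 2-hydroxy-3,5,6-trimethyl-4-(triisopropylsilyloxy)benzoate
Product: 19 methyl 2,4-dihydroxy-3,5,6-trimethylbenzoate
Conditions: Bu4NF, AcOH, THF, 0 °C to rt
Reagents that add atoms: none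
Why: Fluoride-mediated desilylation should free the C4 phenol, the AcOH buffer protecting the methyl ester and the electron-rich phenoxide from base-induced side reactions.

**Step 9**
Reactants: 20 methyl 2,4-dihydroxy-3,6-dimethylbenzoate
Product: 21 methyl 5-chloro-2,4-dihydroxy-3,6-dimethylbenzoate
Conditions: SO2Cl2 (1.05 equiv), Et2O, 0 °C to rt
Reagents that add atoms: sulfuryl chloride, O=S(=O)(Cl)Cl
Why: Electrophilic aromatic chlorination should go to C5', the only unsubstituted ring carbon, which is ortho to the C4' hydroxyl and para to the C2' hydroxyl.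

**Step 10**
Reactants: 21 methyl 5-chloro-2,4-dihydroxy-3,6-dimethylbenzoate
Product: 22 methyl 2,4-bis(benzyloxy)-5-chloro-3,6-dimethylbenzoate
Conditions: BnBr, K2CO3, DMF, 60 °C
Reagents that add atoms: benzyl bromide, BrCc1ccccc1
Why: Williamson ether synthesis, with heating in DMF so that the chelated C2' hydroxyl is alkylated as well as the C4' hydroxyl.

**Step 11**
Reactants: 22 methyl 2,4-bis(benzyloxy)-5-chloro-3,6-dimethylbenzoate
Product: 23 2,4-bis(benzyloxy)-5-chloro-3,6-dimethylbenzoic acid
Conditions: KOH, DMSO/H2O, 90 °C; then aq. HCl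
Reagents that add atoms: potassium hydroxide, [K+].[OH-]
Why: Saponification of a di-ortho-substituted benzoate by poorly solvated hydroxide in wet DMSO should cleave the hindered ester and leave the aryl benzyl ethers and the aryl chloride untouched.

**Step 12**
Reactants: 19 methyl 2,4-dihydroxy-3,5,6-trimethylbenzoate; 23 2,4-bis(benzyloxy)-5-chloro-3,6-dimethylbenzoic acid
Product: 25 methyl 4-{[2,4-bis(benzyloxy)-5-chloro-3,6-dimethylbenzoyl]oxy}-2-hydroxy-3,5,6-trimethylbenzoate, via mixed trifluoroacetic anhydride 24 (not isolated)
Conditions: (CF3CO)2O, PhMe, 0 °C to rt; then aq. NaHCO3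
Reagents that add atoms: none
Why: Trifluoroacetic anhydride-mediated esterification, the mixed anhydride method for hindered depsides, in which 24 has enough alkoxy-stabilized acylium character for the methyl-flanked C4 hydroxyl to attack, the C2 hydroxyl is held in a hydrogen bond to the C1 ester, and any aryl trifluoroacetate is cleaved on bicarbonate work-up.

**Step 13**
Reactants: 25 methyl 4-{[2,4-bis(benzyloxy)-5-chloro-3,6-dimethylbenzoyl]oxy}-2-hydroxy-3,5,6-trimethylbenzoate
Product: 26 methyl 4-[(5-chloro-2,4-dihydroxy-3,6-dimethylbenzoyl)oxy]-2-hydroxy-3,5,6-trimethylbenzoate (CNP0198502.0)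
Conditions: BCl3, C6HMe5, CH2Cl2, −78 °C; aqueous work-up
Reagents that add atoms: none
Why: Lewis acid cleavage of aryl benzyl ethers by BCl3, with pentamethylbenzene as benzyl cation scavenger at low temperature, should spare both esters and, unlike hydrogenolysis, the aryl chloride.

**Compound list**
1 | but-2-yne | CC#CC | starting material
2 | trichloroacetyl chloride | ClC(Cl)(Cl)C(Cl)=O | starting material
3 | dichloroketene | ClC(Cl)=C=O | intermediate (not isolated)
4 | 4,4-dichloro-2,3-dimethylcyclobut-2-en-1-one | CC1=C(C)C(Cl)(Cl)C1=O | intermediate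
5 | 2,3-dimethylcyclobut-2-en-1-one | CC1=C(C)C(=O)C1 | intermediate
6 | ethyl acetate | CCOC(C)=O | starting material
7 | lithium 1,1-dibromo-2-ethoxypropan-2-olate (dibromomethyl adduct) | CCOC(C)([O-])C(Br)Br.[Li+] | intermediate (not isolated)
8 | lithium prop-1-yn-1-olate | CC#C[O-].[Li+] | intermediate (not isolated)
9 | triisopropyl(prop-1-yn-1-yloxy)silane | CC#CO[Si](C(C)C)(C(C)C)C(C)C | intermediate
10 | 2,3-dimethylbuta-1,3-dien-1-one (vinylketene) | O=C=C(C)C(C)=C | intermediate (not isolated)
11 | 2,4-dimethyl-4-(prop-1-en-2-yl)-3-(triisopropylsilyloxy)cyclobut-2-en-1-one, racemic (4-alkenylcyclobutenone) | CC1=C(O[Si](C(C)C)(C(C)C)C(C)C)C(C)(C(C)=C)C1=O | intermediate (not isolated)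
12 | (3E)-2,4,5-trimethyl-3-(triisopropylsilyloxy)hexa-1,3,5-trien-1-one, ketene and isopropenyl groups cis (dienylketene) | O=C=C(C)/C(O[Si](C(C)C)(C(C)C)C(C)C)=C(C)\C(C)=C | intermediate (not isolated)
13 | 2,4,5-trimethyl-3-(triisopropylsilyloxy)cyclohexa-2,4-dien-1-one | CC1=C(O[Si](C(C)C)(C(C)C)C(C)C)C(C)=C(C)CC1=O | intermediate (not isolated)
14 | 2,4,5-trimethyl-3-(triisopropylsilyloxy)phenol | Cc1cc(O)c(C)c(O[Si](C(C)C)(C(C)C)C(C)C)c1C | intermediate
15 | 2-(hydroxymethyl)-3,4,6-trimethyl-5-(triisopropylsilyloxy)phenol | OCc1c(C)c(C)c(O[Si](C(C)C)(C(C)C)C(C)C)c(C)c1O | intermediate (not isolated)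
16 | 2-hydroxy-3,5,6-trimethyl-4-(triisopropylsilyloxy)benzaldehyde | O=Cc1c(C)c(C)c(O[Si](C(C)C)(C(C)C)C(C)C)c(C)c1O | intermediate
17 | 2-hydroxy-3,5,6-trimethyl-4-(triisopropylsilyloxy)benzoic acid | OC(=O)c1c(C)c(C)c(O[Si](C(C)C)(C(C)C)C(C)C)c(C)c1O | intermediate
18 | methyl 2-hydroxy-3,5,6-trimethyl-4-(triisopropylsilyloxy)benzoate | COC(=O)c1c(C)c(C)c(O[Si](C(C)C)(C(C)C)C(C)C)c(C)c1O | intermediate
19 | methyl 2,4-dihydroxy-3,5,6-trimethylbenzoate | COC(=O)c1c(C)c(C)c(O)c(C)c1O | intermediate
20 | methyl 2,4-dihydroxy-3,6-dimethylbenzoate | COC(=O)c1c(C)cc(O)c(C)c1O | starting material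
21 | methyl 5-chloro-2,4-dihydroxy-3,6-dimethylbenzoate | COC(=O)c1c(C)c(Cl)c(O)c(C)c1O | intermediate
22 | methyl 2,4-bis(benzyloxy)-5-chloro-3,6-dimethylbenzoate | COC(=O)c1c(C)c(Cl)c(OCc2ccccc2)c(C)c1OCc1ccccc1 | intermediate
23 | 2,4-bis(benzyloxy)-5-chloro-3,6-dimethylbenzoic acid | OC(=O)c1c(C)c(Cl)c(OCc2ccccc2)c(C)c1OCc1ccccc1 | intermediate
24 | 2,4-bis(benzyloxy)-5-chloro-3,6-dimethylbenzoic trifluoroacetic anhydride | O=C(OC(=O)C(F)(F)F)c1c(C)c(Cl)c(OCc2ccccc2)c(C)c1OCc1ccccc1 | intermediate (not isolated)
25 | methyl 4-{[2,4-bis(benzyloxy)-5-chloro-3,6-dimethylbenzoyl]oxy}-2-hydroxy-3,5,6-trimethylbenzoate | COC(=O)c1c(C)c(C)c(OC(=O)c2c(C)c(Cl)c(OCc3ccccc3)c(C)c2OCc2ccccc2)c(C)c1O | intermediate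
26 | methyl 4-[(5-chloro-2,4-dihydroxy-3,6-dimethylbenzoyl)oxy]-2-hydroxy-3,5,6-trimethylbenzoate | COC(=O)c1c(C)c(C)c(OC(=O)c2c(C)c(Cl)c(O)c(C)c2O)c(C)c1O | target

**Step count**
Total: 13 steps. Longest linear sequence: 9 steps (1, 2, 4, 5, 6, 7, 8, 12, 13).

**Steps most likely to fail**

Step 4 (benzannulation). The unactivated, volatile cyclobutenone may open too slowly, so that it is lost by evaporation or oligomerization. The siloxyalkyne may also undergo a thermal 1,3-silyl shift to a silylketene before the vinylketene is captured, or the vinylketene may dimerize. The fallback makes the same vinylketene 10 at room temperature by a photochemical Wolff rearrangement and keeps the same bond construction. It sets out from 9 and comes back at 14. Commercial 2-methylpent-1-en-3-one F1 would be deprotonated at its ethyl CH2 with LiN(SiMe3)2 in THF at −78 °C and C-acylated with 2,2,2-trifluoroethyl trifluoroacetate to 1,1,1-trifluoro-3,5-dimethylhex-5-ene-2,4-dione F2. Detrifluoroacetylative diazo transfer with methanesulfonyl azide, Et3N and water in MeCN would then give 2-diazo-4-methylpent-4-en-3-one F3. Irradiation of F3 with 9 in CH2Cl2 at rt should trigger migration of the isopropenyl group to give 10, which is trapped as 11. Brief heating in toluene would then complete the four-electron opening and six-electron closure to 14.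

Step 12 (depside coupling). Capture of the acylium-like mixed anhydride by the phenol flanked by two methyls may be slow, so that trifluoroacetylation of the phenol, acylation at O2, or loss of the ortho benzyl group in the acidic medium competes. The fallback changes from acid-mediated acylium capture to base-mediated addition–elimination on a preformed phenoxide. It sets out from 23 and 19 and comes back at 25. Acid 23 would be converted with (COCl)2 and catalytic DMF in CH2Cl2 to 2,4-bis(benzyloxy)-5-chloro-3,6-dimethylbenzoyl chloride F4. Diol 19 would be treated with one equivalent of NaH in THF at 0 °C, which should deprotonate the more acidic, non-chelated C4 hydroxyl, and the sodium phenoxide would be acylated with F4 to give 25.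

Step 5 (ortho-formylation). Formaldehyde delivery to the ortho carbon next to the C6 methyl may be incomplete, the sequence may stall at the hydroxymethyl stage, or the silyl ether may be partly lost under prolonged heating with amine. The fallback installs the carboxyl carbon by halogen–metal exchange and carboxylation. It sets out from 14 and comes back at 17, bypassing steps 5 and 6. Bromination of 14 with N-bromosuccinimide in MeCN at 0 °C should occur at the only free ring carbon to give 2-bromo-3,4,6-trimethyl-5-(triisopropylsilyloxy)phenol F5. Treatment with n-BuLi (2.2 equiv) in THF at −78 °C should form the lithium phenoxide and then exchange bromine for lithium; quenching with CO2 and acidification would give acid 17.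

**Further compounds**
F1 | step 4 | 2-methylpent-1-en-3-one | C=C(C)C(=O)CC
F2 | step 4 | 1,1,1-trifluoro-3,5-dimethylhex-5-ene-2,4-dione | C=C(C)C(=O)C(C)C(=O)C(F)(F)F
F3 | step 4 | 2-diazo-4-methylpent-4-en-3-one | C=C(C)C(=O)C(C)=[N+]=[N-]
F4 | step 12 | 2,4-bis(benzyloxy)-5-chloro-3,6-dimethylbenzoyl chloride | O=C(Cl)c1c(C)c(Cl)c(OCc2ccccc2)c(C)c1OCc1ccccc1
F5 | step 5 | 2-bromo-3,4,6-trimethyl-5-(triisopropylsilyloxy)phenol | Cc1c(Br)c(O)c(C)c(O[Si](C(C)C)(C(C)C)C(C)C)c1C
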